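**Retrosynthetic overview**
- The strategy rests on ring B: ether oxygen on C1', hydroxyls on C2' and C4', pentyl on C6'. This is the oxygen pattern of a folded C11 chain with carbonyls at C2', C4' and C6', so the C1'–C6' bond is cut by a retro-aldol aromatization to a 1-aryloxyundecane-2,4,6-trione carried on the ring A phenol oxygen.
- The triketone is cut at C2'–C3' into an aryloxyacetic N-methoxy-N-methylamide (ring A from methyl orsellinate) and the terminal dianion of nonane-2,4-dione.
- The lactone ring of the isocoumarin is cut at C3–C4 (acylation of the ring A methyl with a hexanoyl unit) and at C1–O2 (enol lactonization).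
- Ring order: ring A is bought, ring B is formed second by the aldol aromatization, the lactone ring is formed third. All phenols travel as methyl ethers until a final BBr3 demethylation.

Key step: step 4

Remark: the 2,4,6-triketone is written in its all-keto form although it should exist largely as enol tautomers; ring B is numbered C1' (ether carbon) to C6' (pentyl carbon), C7' is the first carbon of that pentyl chain, and the isocoumarin carries its usual numbering.

**Step 1**
Reactants: 1 methyl orsellinate (methyl 2,4-dihydroxy-6-methylbenzoate)
Product: 2 methyl 2-hydroxy-4-methoxy-6-methylbenzoate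
Conditions: MeI (1.1 equiv), K2CO3, acetone, reflux
Reagents that add atoms: iodomethane, CI
Why: The 2-hydroxyl is tied up in a hydrogen bond to the ester carbonyl and is far less nucleophilic, so a Williamson etherification with about one equivalent of iodomethane should take the 4-hydroxyl only.

**Step 2**
Reactants: 2 methyl 2-hydroxy-4-methoxy-6-methylbenzoate; 3 2-chloro-N-methoxy-N-methylacetamide
Product: 4 methyl 4-methoxy-2-{2-[methoxy(methyl)amino]-2-oxoethoxy}-6-methylbenzoate
Conditions: K2CO3, NaI (cat.), DMF, 70 °C
Reagents that add atoms: none
Why: Williamson etherification under forcing carbonate conditions with iodide catalysis should alkylate the chelated 2-hydroxyl by SN2 displacement on the α-chloroamide, whose α-protons are too weakly acidic under carbonate for a Dieckmann closure onto the ring A ester.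

**Step 3**
Reactants: 5 nonane-2,4-dione; 4 methyl 4-methoxy-2-{2-[methoxy(methyl)amino]-2-oxoethoxy}-6-methylbenzoate
Product: 7 methyl 4-methoxy-2-methyl-6-[(2,4,6-trioxoundecyl)oxy]benzoate, via dilithio dianion 6 (not isolated)
Conditions: 5 (2 equiv), LiN(iPr)2 (4 equiv), THF, −78 to 0 °C; then 4 (1 equiv), −78 to −20 °C; cold 1 M HCl to pH 5
Reagents that add atoms: none
Why: Twofold deprotonation of the β-diketone should give the 1,3-dianion, which reacts at its terminal CH2 in a Claisen-type acylation of a diketone dianion, while the N-methoxy-N-methylamide stops the addition at the ketone level and the di-ortho-substituted ring A benzoate is too hindered to compete at low temperature.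

**Step 4**
Reactants: 7 methyl 4-methoxy-2-methyl-6-[(2,4,6-trioxoundecyl)oxy]benzoate
Product: 9 methyl 2-(2,4-dihydroxy-6-pentylphenoxy)-4-methoxy-6-methylbenzoate, via aldol adduct 8 (not isolated)
Conditions: KOH (3 equiv), H2O/MeOH, Ar, 0 °C to rt; then 1 M HCl to pH 4
Reagents that add atoms: none
Why: In dilute aqueous hydroxide the triketone should sit as its C3'/C5' polyenolate, and further deprotonation at C1', the terminal carbon acidified by both the C2' carbonyl and the aryloxy oxygen, gives the carbon nucleophile that adds to the C6' ketone; loss of water from adduct 8 and enolization of the C2' and C4' carbonyls then give the resorcinol with no change of oxidation level. The closest known reaction is the base-mediated aldol aromatization of 2,4,6-triketones to 5-alkylresorcinols, the laboratory counterpart of polyketide folding. Ring B closes by forming C1'–C6' in a 6-(enolendo)-exo-trig aldol addition. No stereocentre remains, because the two centres of adduct 8 are erased on aromatization. The step needs C1' and not C7' to act as nucleophile, C-attack on the ketone and not O-cyclization to a 4-pyranone, and attack on C6' and not a Claisen closure onto the ring A ester. The aryloxy group biases terminal enolate formation toward C1', basic conditions keep the carbonyl oxygens as enolates so the acid-type pyranone closure is shut down, and in water a dialkyl ketone is far more electrophilic than a di-ortho-substituted, donor-substituted benzoate.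

**Step 5**
Reactants: 9 methyl 2-(2,4-dihydroxy-6-pentylphenoxy)-4-methoxy-6-methylbenzoate
Product: 10 methyl 2-(2,4-dimethoxy-6-pentylphenoxy)-4-methoxy-6-methylbenzoate
Conditions: MeI (excess), K2CO3, acetone, reflux
Reagents that add atoms: iodomethane, CI
Why: Williamson etherification with excess iodomethane should cap both ring B phenols, which removes the acidic protons before the lithiation step and leaves the hindered ester untouched.

**Step 6**
Reactants: 11 hexanoyl chloride; 12 N,O-dimethylhydroxylamine hydrochloride
Product: 13 N-methoxy-N-methylhexanamide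
Conditions: K2CO3, H2O/EtOAc, 0 °C to rt
Reagents that add atoms: none
Why: Schotten–Baumann N-acylation of the hydroxylamine by the acid chloride under two-phase carbonate conditions is a standard preparation of a Weinreb amide.

**Step 7**
Reactants: 10 methyl 2-(2,4-dimethoxy-6-pentylphenoxy)-4-methoxy-6-methylbenzoate; 13 N-methoxy-N-methylhexanamide
Product: 15 methyl 2-(2,4-dimethoxy-6-pentylphenoxy)-4-methoxy-6-(2-oxoheptyl)benzoate, via benzylic lithium species 14 (not isolated)
Conditions: LiN(iPr)2, THF, −78 °C; then 13, −78 to −40 °C; cold 1 M HCl
Reagents that add atoms: none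
Why: LiN(iPr)2 should deprotonate the ring A methyl, the only position acidified by an ortho ester (lateral lithiation of an ortho-toluate), and the benzylic anion is then acylated by the N-methoxy-N-methylamide, which releases the ketone only on work-up and so prevents double addition.

**Step 8**
Reactants: 15 methyl 2-(2,4-dimethoxy-6-pentylphenoxy)-4-methoxy-6-(2-oxoheptyl)benzoate
Product: 16 8-(2,4-dimethoxy-6-pentylphenoxy)-6-methoxy-3-pentyl-1H-isochromen-1-one
Conditions: TsOH·H2O (cat.), toluene, reflux, 4 Å molecular sieves
Reagents that add atoms: none
Why: In this acid-catalysed enol lactonization the enol of the benzylic ketone, conjugated with ring A, should attack the neighbouring ester through oxygen to close the six-membered lactone with loss of methanol, and acid avoids the base-type C-acylation that would lead to a naphthalene-1,3-diol.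

**Step 9**
Reactants: 16 8-(2,4-dimethoxy-6-pentylphenoxy)-6-methoxy-3-pentyl-1H-isochromen-1-one
Product: 17 8-(2,4-dihydroxy-6-pentylphenoxy)-6-hydroxy-3-pentyl-1H-isochromen-1-one
Conditions: BBr3 (excess), CH2Cl2, −78 °C to rt; then H2O
Reagents that add atoms: none
Why: Excess BBr3 should cleave the three aryl methyl ethers by Lewis-acid-assisted SN2 demethylation, whereas the diaryl ether offers no alkyl carbon for bromide attack and the isocoumarin lactone is expected to survive.

**Compound list**
1 | methyl orsellinate (methyl 2,4-dihydroxy-6-methylbenzoate) | COC(=O)c1c(C)cc(O)cc1O | starting material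
2 | methyl 2-hydroxy-4-methoxy-6-methylbenzoate | COC(=O)c1c(C)cc(OC)cc1O | intermediate
3 | 2-chloro-N-methoxy-N-methylacetamide | CON(C)C(=O)CCl | starting material
4 | methyl 4-methoxy-2-{2-[methoxy(methyl)amino]-2-oxoethoxy}-6-methylbenzoate | CON(C)C(=O)COc1cc(OC)cc(C)c1C(=O)OC | intermediate
5 | nonane-2,4-dione | CCCCCC(=O)CC(C)=O | starting material
6 | dilithium 1,3-dianion of nonane-2,4-dione | [Li+].[Li+].[CH2-]C(=O)[CH-]C(=O)CCCCC | intermediate
7 | methyl 4-methoxy-2-methyl-6-[(2,4,6-trioxoundecyl)oxy]benzoate | CCCCCC(=O)CC(=O)CC(=O)COc1cc(OC)cc(C)c1C(=O)OC | intermediate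
8 | methyl 2-[(2-hydroxy-4,6-dioxo-2-pentylcyclohexyl)oxy]-4-methoxy-6-methylbenzoate (mixture of diastereomers, both centres lost on aromatization) | CCCCCC1(O)CC(=O)CC(=O)C1Oc1cc(OC)cc(C)c1C(=O)OC | intermediate
9 | methyl 2-(2,4-dihydroxy-6-pentylphenoxy)-4-methoxy-6-methylbenzoate | COC(=O)c1c(C)cc(OC)cc1Oc1c(O)cc(O)cc1CCCCC | intermediate
10 | methyl 2-(2,4-dimethoxy-6-pentylphenoxy)-4-methoxy-6-methylbenzoate | COC(=O)c1c(C)cc(OC)cc1Oc1c(OC)cc(OC)cc1CCCCC | intermediate
11 | hexanoyl chloride | CCCCCC(=O)Cl | starting material
12 | N,O-dimethylhydroxylamine hydrochloride | CNOC.Cl | starting material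
13 | N-methoxy-N-methylhexanamide | CCCCCC(=O)N(C)OC | intermediate
14 | methyl 2-(2,4-dimethoxy-6-pentylphenoxy)-6-(lithiomethyl)-4-methoxybenzoate | [Li]Cc1cc(OC)cc(Oc2c(OC)cc(OC)cc2CCCCC)c1C(=O)OC | intermediate
15 | methyl 2-(2,4-dimethoxy-6-pentylphenoxy)-4-methoxy-6-(2-oxoheptyl)benzoate | CCCCCC(=O)Cc1cc(OC)cc(Oc2c(OC)cc(OC)cc2CCCCC)c1C(=O)OC | intermediate
16 | 8-(2,4-dimethoxy-6-pentylphenoxy)-6-methoxy-3-pentyl-1H-isochromen-1-one | CCCCCc1cc2cc(OC)cc(Oc3c(OC)cc(OC)cc3CCCCC)c2c(=O)o1 | intermediate
17 | 8-(2,4-dihydroxy-6-pentylphenoxy)-6-hydroxy-3-pentyl-1H-isochromen-1-one | CCCCCc1cc2cc(O)cc(Oc3c(O)cc(O)cc3CCCCC)c2c(=O)o1 | target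

**Step count**
Total steps: 9. Longest linear sequence: 8 (steps 1 to 5 and 7 to 9, from methyl orsellinate); step 6 is a one-step side branch.

**Steps most likely to fail**

Step 4. Several processes could divert the triketone:
- enolization toward the pentyl side and closure of C7' onto C2', giving the regioisomeric resorcinol;
- O-cyclization to a 4-pyranone during acidification;
- Claisen-type closure of the C1' carbanion onto the ring A ester;
- retro-Claisen cleavage of the chain by hydroxide.

The fallback gives up the aldol construction of ring B and joins two preformed rings. It sets out from compound 2 and comes back at compound 10. Commercial 1,3-dimethoxy-5-pentylbenzene (CCCCCc1cc(OC)cc(OC)c1) is brominated with N-bromosuccinimide in MeCN at 0 °C, para to one methoxy group and ortho to the other, to give 2-bromo-1,5-dimethoxy-3-pentylbenzene F1. An Ullmann diaryl ether coupling of F1 with phenol 2 (CuI, N,N-dimethylglycine, Cs2CO3, dioxane, 110 °C) should then give compound 10 directly.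

Step 3. Proton transfer from the α-aryloxy amide to the dianion could outrun addition, the second deprotonation of the diketone could occur partly at C5 instead of C1, and the triketone could cyclodehydrate during the acidic quench. The fallback replaces the acylation by an aldol addition followed by oxidation. It sets out from compound 4 and comes back at compound 7. Amide 4 is reduced with i-Bu2AlH in THF at −78 °C to methyl 4-methoxy-2-methyl-6-(2-oxoethoxy)benzoate F2. Dianion 6 adds through its terminal carbon to this aldehyde at −78 °C, an addition that is fast and not troubled by the acidity of the product, to give racemic methyl 2-[(2-hydroxy-4,6-dioxoundecyl)oxy]-4-methoxy-6-methylbenzoate F3. Oxidation of the carbinol with Dess–Martin periodinane in CH2Cl2 should then give triketone 7.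

Step 7. The benzylic anion could condense with the ester of a second molecule of 10, or it could be quenched by proton transfer from the enolizable amide 13, returning starting material. The fallback builds the lactone ring by the homophthalic acid route. It sets out from compound 10 and comes back at compound 16. Anion 14 is trapped with CO2, a non-enolizable and very fast electrophile, to give [3-(2,4-dimethoxy-6-pentylphenoxy)-5-methoxy-2-(methoxycarbonyl)phenyl]acetic acid F4. Hydrolysis of the hindered ester with KOH in aqueous DMSO at 120 °C gives 2-(carboxymethyl)-6-(2,4-dimethoxy-6-pentylphenoxy)-4-methoxybenzoic acid F5. Heating F5 with hexanoyl chloride 11 at about 190 °C should give isocoumarin 16 by C-acylation of the homophthalic anhydride formed in the melt, decarboxylation and ring closure.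

**Further compounds**
F1 | step 4 | 2-bromo-1,5-dimethoxy-3-pentylbenzene | CCCCCc1cc(OC)cc(OC)c1Br
F2 | step 3 | methyl 4-methoxy-2-methyl-6-(2-oxoethoxy)benzoate | COC(=O)c1c(C)cc(OC)cc1OCC=O
F3 | step 3 | methyl 2-[(2-hydroxy-4,6-dioxoundecyl)oxy]-4-methoxy-6-methylbenzoate (racemic) | CCCCCC(=O)CC(=O)CC(O)COc1cc(OC)cc(C)c1C(=O)OC
F4 | step 7 | [3-(2,4-dimethoxy-6-pentylphenoxy)-5-methoxy-2-(methoxycarbonyl)phenyl]acetic acid | COC(=O)c1c(CC(=O)O)cc(OC)cc1Oc1c(OC)cc(OC)cc1CCCCC
F5 | step 7 | 2-(carboxymethyl)-6-(2,4-dimethoxy-6-pentylphenoxy)-4-methoxybenzoic acid | OC(=O)Cc1cc(OC)cc(Oc2c(OC)cc(OC)cc2CCCCC)c1C(=O)O
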